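**Strategy**

Everything rests on opening the cyclopentane of the trans-hydrindane between its methyl carbinol carbon and the neighbouring ring CH2. At the ketone oxidation level this carbinol carbon is the acyl carbon of a 4-pentenal hidden in the six-membered carbocycle, a trans-2-vinylcyclohexanecarbaldehyde. Rhodium-catalysed intramolecular hydroacylation joins the formyl carbon to the terminal vinyl carbon and closes the cyclopentanone in one atom-economical operation that leaves the four existing stereocentres untouched. The precursor, a spirocyclic aldehyde, is assembled from a dearomatised diprenyl acylphloroglucinol and an epoxide-derived C8 hydroxy aldehyde by reductive alkylation and a methylenation/Michael spiroannulation; methyl addition to the new ketone completes the target.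

Key step: step 10

Remark on the chemistry: the target is an enolised β-triketone; all its tautomers are treated as one compound, and CIP descriptors refer to the tautomers as drawn. Aldehyde 13 is expected to exist in equilibrium with its five-membered lactol; the open form is drawn.

**Route**

Step 1
Reactants: 1 2,4,6-trihydroxyacetophenone; 2 prenyl bromide (1-bromo-3-methylbut-2-ene)
Product: 3 2-acetyl-3,5-dihydroxy-4,4-bis(3-methylbut-2-en-1-yl)cyclohexa-2,5-dien-1-one
Conditions: NaOMe (2.2 equiv), 2 (2.1 equiv), MeOH, 0 °C
Reagents that add atoms: none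
Why: Base-mediated C-alkylation of the phloroglucinol anion (alkylative dearomatisation) should place both prenyl groups on one ring carbon, the geminal product being separated by chromatography from the 3,5-diprenyl isomer.

Step 2
Reactants: 4 4,4-diethoxybut-1-ene (3-butenal diethyl acetal); 5 methacrolein
Product: 6 (E)-5,5-diethoxy-2-methylpent-2-enal
Conditions: second-generation Grubbs catalyst RuCl2(H2IMes)(PCy3)(=CHPh) (5 mol %), 5 (3 equiv), CH2Cl2, 40 °C
Reagents that add atoms: none
Why: Olefin cross-metathesis of the terminal alkene with the 1,1-disubstituted enal should give the trisubstituted enal with the thermodynamically preferred E geometry, ethene being lost.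

Step 3
Reactants: 6 (E)-5,5-diethoxy-2-methylpent-2-enal
Product: 7 (E)-5,5-diethoxy-2-methylpent-2-en-1-ol
Conditions: iBu2AlH (1.2 equiv), CH2Cl2, −78 °C; aqueous potassium sodium tartrate
Reagents that add atoms: none
Why: 1,2-Reduction of the enal by the aluminium hydride leaves the alkene geometry and the acetal untouched.

Step 4
Reactants: 7 (E)-5,5-diethoxy-2-methylpent-2-en-1-ol
Product: 8 [(2S,3S)-3-(2,2-diethoxyethyl)-2-methyloxiran-2-yl]methanol
Conditions: Ti(OiPr)4 (10 mol %), L-(+)-diethyl tartrate (12 mol %), tBuOOH (2 equiv), 4 Å molecular sieves, CH2Cl2, −20 °C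
Reagents that add atoms: tert-butyl hydroperoxide, CC(C)(C)OO
Why: Sharpless asymmetric epoxidation of the E allylic alcohol with the L-(+)-tartrate should deliver oxygen to the face that gives the (2S,3S)-epoxide, which fixes the future ring carbinol carbon absolutely.

Step 5
Reactants: 8 [(2S,3S)-3-(2,2-diethoxyethyl)-2-methyloxiran-2-yl]methanol
Product: 9 (2R,3S)-3-ethenyl-5,5-diethoxy-2-methylpentane-1,2-diol
Conditions: CH2=CHMgBr (4 equiv), CuI (10 mol %), THF, −30 to 0 °C
Reagents that add atoms: vinylmagnesium bromide, C=C[Mg]Br
Why: Copper-catalysed Grignard opening of the 2,3-epoxy alcohol should occur by SN2 attack with inversion at C3, the only epoxide carbon that is not fully substituted, which sets the vinyl-bearing stereocentre relative to the carbinol.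

Step 6
Reactants: 9 (2R,3S)-3-ethenyl-5,5-diethoxy-2-methylpentane-1,2-diol
Product: 10 (2R,3S)-3-ethenyl-5,5-diethoxy-2-hydroxy-2-methylpentanal
Conditions: SO3·pyridine (3 equiv), DMSO, iPr2NEt, CH2Cl2, 0 °C
Reagents that add atoms: none
Why: Parikh–Doering oxidation converts only the primary alcohol, the tertiary hydroxyl being inert, and avoids glycol cleavage.

Step 7
Reactants: 3 2-acetyl-3,5-dihydroxy-4,4-bis(3-methylbut-2-en-1-yl)cyclohexa-2,5-dien-1-one; 10 (2R,3S)-3-ethenyl-5,5-diethoxy-2-hydroxy-2-methylpentanal
Product: 12 2-acetyl-6-[(2S,3S)-3-ethenyl-5,5-diethoxy-2-hydroxy-2-methylpentyl]-3,5-dihydroxy-4,4-bis(3-methylbut-2-en-1-yl)cyclohexa-2,5-dien-1-one, via alkylidene trione 11 (not isolated)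
Conditions: L-proline (20 mol %), diethyl 2,6-dimethyl-1,4-dihydropyridine-3,5-dicarboxylate (Hantzsch ester, 1.2 equiv), CH2Cl2, 25 °C
Reagents that add atoms: none
Why: Knoevenagel condensation at the only free ring carbon of 3 followed by conjugate transfer hydrogenation of the alkylidene trione (three-component reductive alkylation of a cyclic 1,3-dione) should give clean C-monoalkylation, the side-chain stereocentres taking no part.

Step 8
Reactants: 12 the acetal from step 7
Product: 13 2-acetyl-6-[(2S,3S)-3-ethenyl-2-hydroxy-2-methyl-5-oxopentyl]-3,5-dihydroxy-4,4-bis(3-methylbut-2-en-1-yl)cyclohexa-2,5-dien-1-one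
Conditions: AcOH/THF/H2O (3:1:1), 40 °C
Reagents that add atoms: water, O
Why: Mild acid hydrolysis of the acyclic acetal frees the aldehyde under conditions too weak to cyclise the prenyl groups onto the enols.

Step 9
Reactants: 13 the aldehyde from step 8
Product: 15 (6S,8S,9R,10S)-2-acetyl-9-ethenyl-3,8-dihydroxy-8-methyl-4,4-bis(3-methylbut-2-en-1-yl)-1,5-dioxospiro[5.5]undec-2-ene-10-carbaldehyde, via α-methylene aldehyde 14 (not isolated)
Conditions: aq. CH2O (37 %, 1.1 equiv), pyrrolidine (20 mol %), EtCO2H (20 mol %), iPrOH, 45 °C; then DBU (1.1 equiv), toluene, 25 °C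
Reagents that add atoms: formaldehyde, C=O
Why: Amine-catalysed Mannich condensation/elimination (α-methylenation) makes the enal and the alkylated trione carbon adds to it in a 6-endo-trig Michael reaction; the formyl centre should settle equatorial and trans to the vinyl group by enolisation, and the reversible Michael addition should funnel the spiro centre to the epimer whose axial ring carbonyl belongs to the ionised β-triketone and accepts a hydrogen bond from the axial tertiary hydroxyl.

Step 10
Reactants: 15 the spirocyclic aldehyde from step 9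
Product: 16 trans-fused spiro hydrindanone: the cyclopentanone formed across C9–C10 of 15, the former formyl carbon being the ring ketone (spiro carbon S, ring-fusion carbon next to the ketone S, other ring-fusion carbon R, carbinol carbon S)
Conditions: [Rh(dppe)(acetone)2]BF4 (5 mol %), CH2Cl2, 25 °C
Reagents that add atoms: none
Why: Oxidative addition of the aldehyde C–H bond to cationic monovalent rhodium gives an acyl rhodium hydride, the vinyl group inserts into Rh–H with the metal on the terminal carbon, and C–C reductive elimination from the six-membered acyl alkyl rhodacycle joins the former formyl carbon to the terminal vinyl carbon. The closest known reaction type is the rhodium-catalysed intramolecular hydroacylation of 4-pentenals to cyclopentanones. The cyclopentanone closes in a formal 5-endo-trig sense with respect to the alkene, which the hydrometalation/reductive elimination pathway makes feasible, and it is trans-fused to the cyclohexane. No new stereocentre is formed; the trans ring fusion is carried over from the trans-diequatorial formyl and vinyl groups of 15, and the neutral conditions should not epimerise the α-carbon. The step needs ring closure to win over decarbonylation and alkene isomerisation, which the chelating dppe ligand and the 2,3-disubstituted 4-pentenal geometry should secure. The prenyl groups are trisubstituted and too remote to insert, and the hydrogen-bonded enol should be a poor ligand for the cationic metal in a non-coordinating solvent.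

Step 11
Reactants: 16 the hydrindanone from step 10
Product: 17 target CNP0266834.3: the tertiary methyl carbinol from 16 (spiro carbon S, ring-fusion carbons S and R, six-ring carbinol S, five-ring carbinol R)
Conditions: MeMgBr (5 equiv), CeCl3 (5 equiv), THF, −78 °C; aq. NH4Cl
Reagents that add atoms: methylmagnesium bromide, C[Mg]Br
Why: The weakly basic organocerium reagent should add to the cyclopentanone without enolisation once the enol and the tertiary alcohol are deprotonated, leaving the ring ketone flanked by two quaternary carbons and the enolate-masked triketone intact, and attack from the face of the angular hydrogen next to the carbonyl (away from the two syn-axial hydrogens of the other face) should place methyl pseudo-equatorial and hydroxyl pseudo-axial as in the target.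

**Compound list**

1 | 2,4,6-trihydroxyacetophenone | CC(=O)c1c(O)cc(O)cc1O | starting material
2 | prenyl bromide (1-bromo-3-methylbut-2-ene) | CC(C)=CCBr | starting material
3 | 2-acetyl-3,5-dihydroxy-4,4-bis(3-methylbut-2-en-1-yl)cyclohexa-2,5-dien-1-one | CC(=O)C1=C(O)C(CC=C(C)C)(CC=C(C)C)C(O)=CC1=O | intermediate
4 | 4,4-diethoxybut-1-ene | C=CCC(OCC)OCC | starting material
5 | methacrolein | CC(=C)C=O | starting material
6 | (E)-5,5-diethoxy-2-methylpent-2-enal | CCOC(OCC)C/C=C(\C)C=O | intermediate
7 | (E)-5,5-diethoxy-2-methylpent-2-en-1-ol | CCOC(OCC)C/C=C(\C)CO | intermediate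
8 | [(2S,3S)-3-(2,2-diethoxyethyl)-2-methyloxiran-2-yl]methanol | OC[C@]1(C)O[C@H]1CC(OCC)OCC | intermediate
9 | (2R,3S)-3-ethenyl-5,5-diethoxy-2-methylpentane-1,2-diol | OC[C@](C)(O)[C@H](C=C)CC(OCC)OCC | intermediate
10 | (2R,3S)-3-ethenyl-5,5-diethoxy-2-hydroxy-2-methylpentanal | O=C[C@](C)(O)[C@H](C=C)CC(OCC)OCC | intermediate
11 | 2-acetyl-6-[(2R,3S)-3-ethenyl-5,5-diethoxy-2-hydroxy-2-methylpentylidene]-3-hydroxy-4,4-bis(3-methylbut-2-en-1-yl)cyclohex-2-ene-1,5-dione (alkylidene trione) | CC(=O)C1=C(O)C(CC=C(C)C)(CC=C(C)C)C(=O)C(=C[C@](C)(O)[C@H](C=C)CC(OCC)OCC)C1=O | intermediate (not isolated)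
12 | 2-acetyl-6-[(2S,3S)-3-ethenyl-5,5-diethoxy-2-hydroxy-2-methylpentyl]-3,5-dihydroxy-4,4-bis(3-methylbut-2-en-1-yl)cyclohexa-2,5-dien-1-one | CC(=O)C1=C(O)C(CC=C(C)C)(CC=C(C)C)C(O)=C(C[C@](C)(O)[C@H](C=C)CC(OCC)OCC)C1=O | intermediate
13 | 2-acetyl-6-[(2S,3S)-3-ethenyl-2-hydroxy-2-methyl-5-oxopentyl]-3,5-dihydroxy-4,4-bis(3-methylbut-2-en-1-yl)cyclohexa-2,5-dien-1-one | CC(=O)C1=C(O)C(CC=C(C)C)(CC=C(C)C)C(O)=C(C[C@](C)(O)[C@H](C=C)CC=O)C1=O | intermediate
14 | 2-acetyl-6-[(2S,3R)-3-ethenyl-4-formyl-2-hydroxy-2-methylpent-4-en-1-yl]-3,5-dihydroxy-4,4-bis(3-methylbut-2-en-1-yl)cyclohexa-2,5-dien-1-one (α-methylene aldehyde) | CC(=O)C1=C(O)C(CC=C(C)C)(CC=C(C)C)C(O)=C(C[C@](C)(O)[C@H](C=C)C(=C)C=O)C1=O | intermediate (not isolated)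
15 | (6S,8S,9R,10S)-2-acetyl-9-ethenyl-3,8-dihydroxy-8-methyl-4,4-bis(3-methylbut-2-en-1-yl)-1,5-dioxospiro[5.5]undec-2-ene-10-carbaldehyde | CC(=O)C1=C(O)C(CC=C(C)C)(CC=C(C)C)C(=O)[C@@]2(C[C@H](C=O)[C@@H](C=C)[C@@](C)(O)C2)C1=O | intermediate
16 | trans-fused spiro hydrindanone (cyclopentanone closed across C9–C10 of 15; spiro S, ring fusion S and R, carbinol S) | CC(=O)C1=C(O)C(CC=C(C)C)(CC=C(C)C)C(=O)[C@@]2(C[C@H]3[C@@H](CCC3=O)[C@@](C)(O)C2)C1=O | intermediate
17 | CNP0266834.3 (spiro S, ring fusion S and R, six-ring carbinol S, five-ring carbinol R) | CC(=O)C1=C(O)C(CC=C(C)C)(CC=C(C)C)C(=O)[C@@]2(C[C@H]3[C@@H](CC[C@@]3(C)O)[C@@](C)(O)C2)C1=O | target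

**Step count**

Total steps: 11. Longest linear sequence: 10 steps (steps 2 to 11, from 4 and 5 to 17); step 1 is a one-step branch.

**Steps most likely to fail**

Step 9. Formaldehyde may be consumed by hydroxymethylation or Mannich reaction at the nucleophilic ring carbon, or may over-react at the product aldehyde, and equilibration of the spiro centre may be too slow to correct a poor kinetic facial preference. The fallback sets out from 13 and returns at 15; it brings the extra carbon in at the aldehyde oxidation level and without formaldehyde. Treatment of 13 with tert-butoxybis(dimethylamino)methane should give the dimethylaminomethylene aldehyde F1. With acetic acid the ring carbon should then displace dimethylamine by intramolecular addition–elimination and close the six-membered ring as the spirocyclic cyclohexene carbaldehyde F2, expected as a mixture at the spiro carbon. Conjugate transfer hydrogenation of F2 (Hantzsch ester, dibenzylammonium trifluoroacetate) followed by DBU in toluene, which equilibrates the formyl and spiro centres through the retro-Michael/Michael manifold, should give 15.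

Step 10. The acyl rhodium hydride may decarbonylate and leave an inactive carbonyl complex, the triketone enolate may sequester the cationic metal, or the vinyl group may isomerise. The fallback sets out from 15 and returns at 16; it uses a covalently bound directing group. Condensation of 15 with 2-amino-3-methylpyridine should give the pyridyl aldimine F3. With RhCl(PPh3)3 (10 mol %) in toluene at 110 °C the pyridine nitrogen holds the iminoacyl rhodium hydride in a five-membered chelate that cannot decarbonylate, and vinyl insertion and reductive elimination should form the same ring bond to give the cyclic ketimine F4. Hydrolysis of F4 with aqueous oxalic acid should give 16.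

Step 11. Facial discrimination at the cyclopentanone carbonyl may be poor, and enolisation may lead to epimerisation of the ring fusion or retro-Michael opening of the six-membered ring. The fallback sets out from 16 and returns at 17; the carbinol configuration is then set by axial attack of water, not by attack of a methyl nucleophile. Wittig methylenation of 16 (Ph3P=CH2 from Ph3PCH3Br and KOtBu, THF, 0 °C) should give the exocyclic alkene F5. Oxymercuration with Hg(OAc)2 in THF/H2O should take place at the 1,1-disubstituted alkene faster than at the trisubstituted prenyl alkenes, with water entering pseudo-axially at the tertiary carbon to give the organomercurial F6. Demercuration of F6 with NaBH4 should give 17.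

Further compounds
F1 | step 9 | 2-acetyl-6-[(2S,3R)-4-(dimethylaminomethylene)-3-ethenyl-2-hydroxy-2-methyl-5-oxopentyl]-3,5-dihydroxy-4,4-bis(3-methylbut-2-en-1-yl)cyclohexa-2,5-dien-1-one | CC(=O)C1=C(O)C(CC=C(C)C)(CC=C(C)C)C(O)=C(C[C@](C)(O)[C@H](C=C)C(=CN(C)C)C=O)C1=O
F2 | step 9 | 2-acetyl-9-ethenyl-3,8-dihydroxy-8-methyl-4,4-bis(3-methylbut-2-en-1-yl)-1,5-dioxospiro[5.5]undeca-2,10-diene-10-carbaldehyde (spiro carbon unassigned, other centres as in 15) | CC(=O)C1=C(O)C(CC=C(C)C)(CC=C(C)C)C(=O)C2(C=C(C=O)[C@@H](C=C)[C@@](C)(O)C2)C1=O
F3 | step 10 | N-(3-methylpyridin-2-yl) aldimine of 15 | CC(=O)C1=C(O)C(CC=C(C)C)(CC=C(C)C)C(=O)[C@@]2(C[C@H](C=Nc3ncccc3C)[C@@H](C=C)[C@@](C)(O)C2)C1=O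
F4 | step 10 | N-(3-methylpyridin-2-yl) ketimine of 16 | CC(=O)C1=C(O)C(CC=C(C)C)(CC=C(C)C)C(=O)[C@@]2(C[C@H]3[C@@H](CCC3=Nc4ncccc4C)[C@@](C)(O)C2)C1=O
F5 | step 11 | exocyclic methylene analogue of 16 (C=CH2 in place of the ring C=O) | CC(=O)C1=C(O)C(CC=C(C)C)(CC=C(C)C)C(=O)[C@@]2(C[C@H]3[C@@H](CCC3=C)[C@@](C)(O)C2)C1=O
F6 | step 11 | acetoxymercuriomethyl carbinol (17 with CH2HgOAc in place of the new methyl group) | CC(=O)C1=C(O)C(CC=C(C)C)(CC=C(C)C)C(=O)[C@@]2(C[C@H]3[C@@H](CC[C@@]3(C[Hg]OC(C)=O)O)[C@@](C)(O)C2)C1=O
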